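## Structural features

The target, (2R,4R,6S,9S,10S)-4,10-dibromo-9-chloro-5,5,9-trimethyl-1-methylidenespiro[5.5]undecan-2-ol, is a spiro[5.5]undecane in which ring A (C1–C6) and ring B (C6–C11) share the quaternary C6, which sits next to the gem-dimethyl quaternary C5. Ring A carries the exocyclic methylene at C1, an axial allylic carbinol at C2 and an equatorial neopentyl bromide at C4; the C2 hydroxyl and the C4 bromine are 1,3-trans, and the hydroxyl is syn to the ring B methylene C7. Ring B carries the tertiary chloride and a methyl group at C9 and the secondary bromide at C10; the two halogens are trans and both equatorial (methyl axial), and the bromine is cis to C5 across the ring. Fragile points are the tertiary chloride (ionisation and loss of HCl), the secondary bromides (base-induced elimination, reduction by zinc or low-valent metals), any β-bromo carbonyl intermediate (loss of HBr), any enolate with a γ-bromide (1,3-closure to a cyclopropane) and the allylic alcohol. The real difficulty is stereochemical: the diequatorial bromochloride cannot come from an untethered trans-diaxial opening of a bromonium ion once the bulky C5 is on C6, so the halogens must be installed while C6 still bears hydrogen. C6 must then be made quaternary in the correct sense relative to C9 and C10, and C4 must be related to C6 although ring B differentiates the two faces of ring A only weakly. The key step uses the C2–C3–C4 array of ring A: C2 is α to the C1 carbonyl (radical site), C3 is a plain methylene (alkene terminus) and C4 carries bromine next to C5, which is what addition of a ketone-stabilised radical followed by bromine return produces.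

## Logic of the disconnections

16 ⇒ 15. The C2–H bond is cut (carbinol back to ketone). This lets C2 be set last by hydride delivery, which must come from the open face to leave the hydroxyl axial. The forward step must be a clean 1,2-reduction of an enone that also carries a β-bromide.

15 ⇒ 13. The C2–O bond is cut. C2 is the only allylic CH2 of 13, so the oxygen can be introduced without a directing group and the ring A ketone chemistry stays short. The forward step must be a non-basic allylic oxidation, and both C2 epimers must converge on 15.

13 ⇒ 12. The C1=CH2 bond is cut to the C1 ketone. This returns the carbonyl that activates C2 for the ring closure. The forward step must methylenate a ketone flanked by a spiro quaternary carbon without enolising it.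

12 ⇒ 11. The C2–C3 and C4–Br bonds are cut (ring A opened). One isomerisation builds the ring and the neopentyl bromide, which substitution chemistry cannot reach, and the precursor is an acyclic bromomethyl ketone on a finished ring B. The forward step must be 6-endo selective, must leave three other carbon–halogen bonds alone, and must deliver bromine to C4 on the face that corresponds to 12.

11 ⇒ 8. The C1–C2 bond is cut (one-carbon homologation of a carboxylic acid). The acid is the direct product of an ester-enolate rearrangement, so no redox adjustment is needed. The forward step must add one carbon to a very hindered acyl group without base.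

8 ⇒ 5. The C5–C6 bond is cut by a retro-[3,3] shift to a prenyl ester. Both adjacent quaternary carbons and the vinyl group come from one intramolecular step. The forward step must form the bond on the face of C6 cis to the C10 bromine; this is the weakest stereochemical point before the key step.

5 ⇒ 2 + 3. The ester C–O bond and the C9–Cl bond are cut. Opening the lactone delivers the tertiary chloride with retention and the activated acyl group in one operation. The forward step must pass through a bromonium ion and not an open cation.

2 ⇒ 1. The C9–O and C10–Br bonds are cut. The single stereocentre of 1 dictates both new centres through the tether. The forward step must be an anti addition across the ring alkene led by the carboxyl group.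

## Other disconnections considered

Alternative 1: The cut is C1–C6. In the forward step the open-chain phenol A2, which carries a 2-bromoalkene, would undergo oxidative addition to Pd(PPh3)4 (zerovalent palladium) and para-alkenylation of its phenoxide, giving the spirodienone A1. In its favour, the exocyclic methylene and the C2 oxygen are in place before ring A closes, and ring B is symmetric at that stage, so C6 is not yet a stereocentre. On ring A oxygenation this alternative is better than the chosen plan, which needs a late methylenation, an allylic oxidation and a reduction. Against it, C4 carries an ester that must become the neopentyl bromide by a decarboxylative bromination through the same kind of C4 radical, so on C4 the two plans are equal. Ring B arrives as a dienone and still needs the C9 methyl, the C9 chloride and the C10 bromide, placed relative to C6 on a spiro ring where diaxial bromonium opening gives the wrong arrangement; here the alternative is worse. Mechanistically it is a two-electron palladium process against a radical chain. In step count it should be clearly longer.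

Alternative 2: The cuts are C6–C7 and C10–C11. The ring A aldehyde A4 would add through its enol or enamine to but-3-en-2-one A5, and aldol condensation would close ring B to the spiro enone A3. In its favour, the route is convergent, the annulation type is robust for α,α-disubstituted aldehydes, and the C4 bromide with its configuration comes from a separately made building block. On C4 this alternative is better than the chosen plan. Against it, C6 is flanked by C5 and the methylidene carbon, so the Michael step is hindered, and the β,γ-unsaturated aldehyde can slip into conjugation. C6 would be set only under the influence of C4, and ring B must afterwards be turned from an enone into the C9/C10 bromochloride in the correct sense relative to C6, which the chosen plan settles first and stereospecifically. The C2 oxidation is the same in both plans. Ring construction is about as short, but the ring B elaboration should make the whole sequence longer.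

Alternative 3: The cut is C5–C6. The bromochloride A7 would ionise at C5 in hexafluoroisopropanol to an enantiopure bromonium ion; the tetrasubstituted exocyclic alkene would open it at C5, and the C1 cation would lose a proton to give A6. In its favour, one step forms the neopentyl bromide, the gem-dimethyl carbon, the spiro centre and the exocyclic methylene, and C4 is transferred from an enantioenriched bromochloride. On ring A assembly and on C4 this alternative is the equal or the better of the chosen plan. Against it, proton loss can also give endocyclic alkenes, and ring B is a symmetric ketal that must later be desymmetrised relative to the distant C4 (C10 versus C8, then an equatorial tertiary chloride), the same late-stage problem as in Alternative 2. The C2 oxygen is still missing. Mechanistically it is cationic against radical; the count to ring A is lower, the count to the target probably not.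

Key step: step 5

Remark: the bromolactone 2 is drawn as the δ-lactone (oxygen on the tertiary carbon). If the γ-lactone regioisomer formed instead, step 2 would pass through the same bromonium ion and give the same 4.

Remark on numbering: spiro numbering C1–C11 as in the names below; ring A = C1–C6, ring B = C6–C11.

## Steps

Step 1
Reactants: 1 (R)-4-methylcyclohex-3-ene-1-carboxylic acid
Product: 2 (1S,4R,6S)-6-bromo-1-methyl-2-oxabicyclo[2.2.2]octan-3-one
Conditions: NBS (1.05 equiv), MeCN, 0 °C to rt, dark
Reagents that add atoms: N-bromosuccinimide, O=C1CCC(=O)N1Br
Why: Bromolactonisation: the carboxyl group can reach the ring alkene only from its own face, so the bromonium ion forms on the opposite face and is opened at the tertiary carbon. This fixes C9–O cis and C10–Br trans to the carboxyl carbon, (9S,10S) in target numbering, from the single stereocentre of 1.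

Step 2
Reactants: 2 (1S,4R,6S)-6-bromo-1-methyl-2-oxabicyclo[2.2.2]octan-3-one; 3 3-methylbut-2-en-1-ol
Product: 5 3-methylbut-2-en-1-yl (1R,3S,4S)-3-bromo-4-chloro-4-methylcyclohexane-1-carboxylate, via acid chloride 4 (not isolated)
Conditions: SOCl2, ZnCl2 (5 mol %), 60 °C; evaporate; then 3, pyridine, DMAP (cat.), CH2Cl2, 0 °C
Reagents that add atoms: thionyl chloride, O=S(Cl)Cl
Why: Lewis-acid-assisted alkyl–oxygen cleavage of a lactone by SOCl2 (the reaction type that turns lactones into ω-chloroacyl chlorides): the C9–O bond ionises with participation of the C10 bromine and chloride opens the bromonium ion at the tertiary carbon trans to bromine, so C9 keeps its configuration by double inversion. The acyl chloride 4 is then esterified with 3 (acylation of an alcohol by an acid chloride); C6 is not touched.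

Step 3
Reactants: 5 3-methylbut-2-en-1-yl (1R,3S,4S)-3-bromo-4-chloro-4-methylcyclohexane-1-carboxylate
Product: 8 (1R,3S,4S)-3-bromo-4-chloro-4-methyl-1-(2-methylbut-3-en-2-yl)cyclohexane-1-carboxylic acid, via ketene silyl acetal 6 (not isolated), via trimethylsilyl ester 7 (not isolated)
Conditions: LiN(iPr)2 (1.2 equiv) added to 5 and Me3SiCl (3 equiv), THF/DMPU, −78 °C; then 60 °C; 1 M HCl work-up; separation of the C6 epimers
Reagents that add atoms: none
Why: Ireland–Claisen rearrangement: 6 undergoes a chair-like [3,3] shift that joins C6 to the dimethyl-substituted allyl terminus and so builds the two adjacent quaternary carbons with the vinyl group in place; silylation in situ keeps the free enolate from closing onto C10–Br. C6 is set by the face of 6 that is attacked: the face syn to an axial C10 bromine is blocked, so 8 has to arise by equatorial attack on the ring B chair with both halogens equatorial (the more polar chair, favoured by the polar medium), whereas equatorial attack on the flipped chair gives the C6 epimer, and the substrate offers no strong bias between the two. Both C6 epimers are therefore expected and 8 is separated by chromatography or crystallisation.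

Step 4
Reactants: 8 (1R,3S,4S)-3-bromo-4-chloro-4-methyl-1-(2-methylbut-3-en-2-yl)cyclohexane-1-carboxylic acid
Product: 11 2-bromo-1-[(1R,3S,4S)-3-bromo-4-chloro-4-methyl-1-(2-methylbut-3-en-2-yl)cyclohexyl]ethan-1-one, via acid chloride 9 (not isolated), via diazoketone 10 (not isolated)
Conditions: (COCl)2, DMF (cat.), CH2Cl2, 0 °C to rt; evaporate; CH2N2 (3 equiv), Et2O, 0 °C; then 48% aq. HBr, 0 °C
Reagents that add atoms: diazomethane, C=[N+]=[N-]; hydrogen bromide, Br
Why: Acid chloride formation, acylation of diazomethane to the diazoketone (first stage of an Arndt–Eistert sequence) and hydrobromination of the diazoketone give the bromomethyl ketone regiospecifically, with no enolate and no stereocentre involved. Excess diazomethane takes up the HCl.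

Step 5
Reactants: 11 2-bromo-1-[(1R,3S,4S)-3-bromo-4-chloro-4-methyl-1-(2-methylbut-3-en-2-yl)cyclohexyl]ethan-1-one
Product: 12 (4R,6R,9S,10S)-4,10-dibromo-9-chloro-5,5,9-trimethylspiro[5.5]undecan-1-one
Conditions: CuBr (5 mol %), tris(2-pyridylmethyl)amine (5 mol %), AIBN (10 mol %), ClCH2CH2Cl (0.02 M, degassed), 80 °C; separation of the C4 epimers
Reagents that add atoms: none
Why: CuBr with tris(2-pyridylmethyl)amine (monovalent copper) abstracts the activated bromine of 11 and leaves CuBr2 (divalent copper) as the persistent bromine donor; the primary α-keto radical at C2 adds to the terminal vinyl carbon C3 and the secondary C4 radical takes bromine back, so the step is a redox-neutral isomerisation. The closest known reaction type is the halogen-atom-transfer radical cyclisation (Kharasch type) of α-halo carbonyl compounds, including iodine-transfer closures of α-iodo ketones to cyclohexanones. Ring A closes in the 6-endo-trig mode: 5-exo attack at C4 would place the sp2 carbonyl carbon in a five-membered transition state and form a bond next to the quaternary C5, whereas the electrophilic radical prefers the unsubstituted terminus. The new stereocentre C4 is set when bromine is delivered equatorially to the chair-like C4 radical, the axial face being screened by the axial ring B methylene on C6; 12 results from the chair in which C11 is equatorial and C7 axial on ring A. The two chairs differ only in which ring B methylene is axial, so the substrate offers at best a modest bias; the C4 epimer is expected alongside and is removed by chromatography. Chemoselectivity among the carbon–halogen bonds is secured because only the α-keto bromide is activated toward monovalent copper; the secondary bromide and tertiary chloride of ring B and the neopentyl bromide of 12 should not be re-activated. High dilution and slow radical generation keep reduction of the α-keto radical and intermolecular addition below the rate of ring closure.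

Step 6
Reactants: 12 (4R,6R,9S,10S)-4,10-dibromo-9-chloro-5,5,9-trimethylspiro[5.5]undecan-1-one
Product: 13 (4R,6S,9S,10S)-4,10-dibromo-9-chloro-5,5,9-trimethyl-1-methylidenespiro[5.5]undecane
Conditions: Cp2Ti(μ-Cl)(μ-CH2)AlMe2 (2 equiv), pyridine (cat.), THF/toluene, −40 °C to rt
Reagents that add atoms: Cp2Ti(μ-Cl)(μ-CH2)AlMe2, C[Al-]1(C)C[Ti]([Cl+]1)(C2C=CC=C2)C3C=CC=C3
Why: Tebbe-type carbonyl methylenation through the titanium methylidene Cp2Ti=CH2 and an oxatitanacyclobutane: the reagent is small, oxophilic and non-basic, so the hindered C1 ketone should react without enolisation, which would invite 1,3-closure onto C4–Br, while THF and pyridine bind the aluminium by-product and keep it from ionising the tertiary chloride. No stereocentre is formed; the C6 descriptor changes from R to S only because C1 drops below C5 in priority.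

Step 7
Reactants: 13 (4R,6S,9S,10S)-4,10-dibromo-9-chloro-5,5,9-trimethyl-1-methylidenespiro[5.5]undecane
Product: 15 (4R,6S,9S,10S)-4,10-dibromo-9-chloro-5,5,9-trimethyl-1-methylidenespiro[5.5]undecan-2-one, via allylic alcohol 14 (not isolated)
Conditions: SeO2 (0.5 equiv), tBuOOH (3 equiv), CH2Cl2, rt; aqueous work-up; crude 14, Dess–Martin periodinane (1,1,1-triacetoxy-1,1-dihydro-1,2-benziodoxol-3(1H)-one), CH2Cl2, 0 °C to rt; 15 used at once
Reagents that add atoms: selenium dioxide, O=[Se]=O; tert-butyl hydroperoxide (terminal oxidant that restores SeO2), CC(C)(C)OO
Why: SeO2-catalysed allylic oxidation (ene reaction, then [2,3]-sigmatropic shift) can only functionalise C2, the sole allylic CH2, and returns the double bond to the exocyclic position. The face of oxygen delivery is not secure, because the usual preference for the axial carbinol is opposed here by the axial C7 methylene, so the crude carbinols 14 are converged by Dess–Martin oxidation to the single enone 15. The non-basic oxidant and the equatorial, poorly aligned C4–Br bond should hold back β-elimination.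

Step 8
Reactants: 15 (4R,6S,9S,10S)-4,10-dibromo-9-chloro-5,5,9-trimethyl-1-methylidenespiro[5.5]undecan-2-one
Product: 16 (2R,4R,6S,9S,10S)-4,10-dibromo-9-chloro-5,5,9-trimethyl-1-methylidenespiro[5.5]undecan-2-ol
Conditions: (S)-2-methyl-CBS-oxazaborolidine [(S)-1-methyl-3,3-diphenyltetrahydro-1H,3H-pyrrolo[1,2-c][1,3,2]oxazaborole] (20 mol %), catecholborane (1.5 equiv), toluene/CH2Cl2, −78 °C; MeOH quench, aqueous work-up
Reagents that add atoms: none
Why: Corey–Bakshi–Shibata reduction gives 1,2-reduction of the enone. With C1 (alkenyl) as the large and C3 as the small group, the (S)-catalyst delivers hydride to the face that leads to the (2R) carbinol. The substrate prefers the same face because axial approach is hindered by the axial C7 methylene, so the hydroxyl ends axial and trans to C4–Br.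

## Compound list

1 | (R)-4-methylcyclohex-3-ene-1-carboxylic acid | OC(=O)[C@@H]1CCC(C)=CC1 | starting material
2 | (1S,4R,6S)-6-bromo-1-methyl-2-oxabicyclo[2.2.2]octan-3-one | O=C1O[C@@]2(C)CC[C@@H]1C[C@@H]2Br | intermediate
3 | 3-methylbut-2-en-1-ol | CC(C)=CCO | starting material
4 | (1R,3S,4S)-3-bromo-4-chloro-4-methylcyclohexane-1-carbonyl chloride | ClC(=O)[C@@H]1CC[C@](C)(Cl)[C@@H](Br)C1 | intermediate (not isolated)
5 | 3-methylbut-2-en-1-yl (1R,3S,4S)-3-bromo-4-chloro-4-methylcyclohexane-1-carboxylate | CC(C)=CCOC(=O)[C@@H]1CC[C@](C)(Cl)[C@@H](Br)C1 | intermediate
6 | {[(3S,4S)-3-bromo-4-chloro-4-methylcyclohexylidene][(3-methylbut-2-en-1-yl)oxy]methoxy}trimethylsilane (both double-bond isomers) | C[Si](C)(C)OC(OCC=C(C)C)=C1CC[C@](C)(Cl)[C@@H](Br)C1 | intermediate (not isolated)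
7 | trimethylsilyl (1R,3S,4S)-3-bromo-4-chloro-4-methyl-1-(2-methylbut-3-en-2-yl)cyclohexane-1-carboxylate | C[Si](C)(C)OC(=O)[C@]1(C(C)(C)C=C)CC[C@](C)(Cl)[C@@H](Br)C1 | intermediate (not isolated)
8 | (1R,3S,4S)-3-bromo-4-chloro-4-methyl-1-(2-methylbut-3-en-2-yl)cyclohexane-1-carboxylic acid | OC(=O)[C@]1(C(C)(C)C=C)CC[C@](C)(Cl)[C@@H](Br)C1 | intermediate
9 | (1R,3S,4S)-3-bromo-4-chloro-4-methyl-1-(2-methylbut-3-en-2-yl)cyclohexane-1-carbonyl chloride | ClC(=O)[C@]1(C(C)(C)C=C)CC[C@](C)(Cl)[C@@H](Br)C1 | intermediate (not isolated)
10 | 2-diazo-1-[(1R,3S,4S)-3-bromo-4-chloro-4-methyl-1-(2-methylbut-3-en-2-yl)cyclohexyl]ethan-1-one | [N-]=[N+]=CC(=O)[C@]1(C(C)(C)C=C)CC[C@](C)(Cl)[C@@H](Br)C1 | intermediate (not isolated)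
11 | 2-bromo-1-[(1R,3S,4S)-3-bromo-4-chloro-4-methyl-1-(2-methylbut-3-en-2-yl)cyclohexyl]ethan-1-one | BrCC(=O)[C@]1(C(C)(C)C=C)CC[C@](C)(Cl)[C@@H](Br)C1 | intermediate (precursor of the key step)
12 | (4R,6R,9S,10S)-4,10-dibromo-9-chloro-5,5,9-trimethylspiro[5.5]undecan-1-one | O=C1CC[C@@H](Br)C(C)(C)[C@]12CC[C@](C)(Cl)[C@@H](Br)C2 | intermediate (product of the key step)
13 | (4R,6S,9S,10S)-4,10-dibromo-9-chloro-5,5,9-trimethyl-1-methylidenespiro[5.5]undecane | C=C1CC[C@@H](Br)C(C)(C)[C@]12CC[C@](C)(Cl)[C@@H](Br)C2 | intermediate
14 | (2RS,4R,6S,9S,10S)-4,10-dibromo-9-chloro-5,5,9-trimethyl-1-methylidenespiro[5.5]undecan-2-ol (C2 epimers) | C=C1C(O)C[C@@H](Br)C(C)(C)[C@]12CC[C@](C)(Cl)[C@@H](Br)C2 | intermediate (not isolated)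
15 | (4R,6S,9S,10S)-4,10-dibromo-9-chloro-5,5,9-trimethyl-1-methylidenespiro[5.5]undecan-2-one | C=C1C(=O)C[C@@H](Br)C(C)(C)[C@]12CC[C@](C)(Cl)[C@@H](Br)C2 | intermediate
16 | (2R,4R,6S,9S,10S)-4,10-dibromo-9-chloro-5,5,9-trimethyl-1-methylidenespiro[5.5]undecan-2-ol | C=C1[C@H](O)C[C@@H](Br)C(C)(C)[C@]12CC[C@](C)(Cl)[C@@H](Br)C2 | target

Total step count: 8. Longest linear sequence: 8 steps (1 to 16).

## Least certain steps

Step 5 (key step). Bromine is likely to be delivered to both faces of the C4 radical, because the two ring A chairs differ only through remote ring B substituents. In addition, the electron-poor α-keto radical may be reduced by monovalent copper before it cyclises, which would cost the bromine without ring closure. Fallback, from 11 back to 12: displacement of the α-keto bromide with KSC(=S)OEt in acetone would give the S-(2-oxoalkyl) O-ethyl dithiocarbonate F1. Dilauroyl peroxide in refluxing ClCH2CH2Cl would effect a xanthate-group-transfer 6-endo cyclisation to the C4 dithiocarbonate of the spiro ketone F2. Heating F2 with excess ethyl 2-bromo-2-methylpropanoate and dicumyl peroxide in chlorobenzene would then exchange the dithiocarbonate for bromine through the same C4 radical and give 12. This replaces the copper redox cycle by a degenerate group transfer with long radical lifetimes and a bulky bromine donor; the C4 epimers would still have to be separated.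

Step 3. Poor facial selectivity at C6 is the main risk. The ring B chair with axial halogens offers an unhindered equatorial approach on the other face, which leads to the C6 epimer. Loss of bromide by 1,3-closure of the enolate before silylation is a second risk. Fallback, from 1 and 3 back to 9: carbodiimide esterification would give the prenyl ester F3. Ester-enolate Claisen rearrangement under the conditions of step 3 would give the racemic quaternary acid F4, since the stereocentre is erased in the enolate. Resolution through a diastereomeric salt with 1-phenylethylamine would give the (R)-acid F5. Bromolactonisation with NBS would give the bromolactone F6, in which the tether forces bromine trans to the carboxyl carbon and therefore cis to C5. The electron-rich trisubstituted ring alkene should take up bromine ahead of the hindered vinyl group, although lactonisation through the vinyl group is a competing path that would have to be watched. SOCl2 with ZnCl2 would open F6 through the bromonium ion on that face, with chloride entering at the tertiary carbon, to give 9, where the route continues with diazomethane.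

Step 2. Ionisation of the tertiary C–O bond without bromine participation would lead to proton loss or to chloride entering from both faces, and prenol may ionise if HCl is not removed. Fallback, from 2 back to 5: HCl gas with catalytic ZnCl2 in CH2Cl2 would open the lactone to the bromochloro acid F7, which is isolated and coupled with 3 by dicyclohexylcarbodiimide and DMAP to give 5.

Step 7. Loss of HBr from the β-bromo enone on oxidation or on silica, over-oxidation, and self-condensation of the α-methylene ketone on standing are the risks. Fallback, from 14 (here isolated) to 16: the C2 epimers of 14 would be separated, the (2R) epimer being 16 itself. The (2S) epimer would be inverted under Mitsunobu conditions (4-nitrobenzoic acid, PPh3, diisopropyl azodicarboxylate) to the (2R) 4-nitrobenzoate F8, and K2CO3 in MeOH would release 16 without passing through 15.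

Step 6. Incomplete conversion of the very hindered ketone, or enolisation, are the risks. Fallback, from 12 back to 13: addition of Me3SiCH2Li premixed with CeCl3 at −78 °C would give the β-hydroxysilane F9, and HF·pyridine would eliminate it to 13 (Peterson olefination).

## Further compounds

F1 | step 5 | O-ethyl S-{2-[(1R,3S,4S)-3-bromo-4-chloro-4-methyl-1-(2-methylbut-3-en-2-yl)cyclohexyl]-2-oxoethyl} carbonodithioate | CCOC(=S)SCC(=O)[C@]1(C(C)(C)C=C)CC[C@](C)(Cl)[C@@H](Br)C1
F2 | step 5 | O-ethyl S-[(6R,9S,10S)-10-bromo-9-chloro-5,5,9-trimethyl-1-oxospiro[5.5]undecan-4-yl] carbonodithioate (C4 epimers) | O=C1CCC(SC(=S)OCC)C(C)(C)[C@]12CC[C@](C)(Cl)[C@@H](Br)C2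
F3 | step 3 | 3-methylbut-2-en-1-yl (1R)-4-methylcyclohex-3-ene-1-carboxylate | CC(C)=CCOC(=O)[C@@H]1CCC(C)=CC1
F4 | step 3 | rac-4-methyl-1-(2-methylbut-3-en-2-yl)cyclohex-3-ene-1-carboxylic acid | OC(=O)C1(C(C)(C)C=C)CCC(C)=CC1
F5 | step 3 | (1R)-4-methyl-1-(2-methylbut-3-en-2-yl)cyclohex-3-ene-1-carboxylic acid | OC(=O)[C@]1(C(C)(C)C=C)CCC(C)=CC1
F6 | step 3 | (1S,4R,6S)-6-bromo-1-methyl-4-(2-methylbut-3-en-2-yl)-2-oxabicyclo[2.2.2]octan-3-one | O=C1O[C@@]2(C)CC[C@]1(C(C)(C)C=C)C[C@@H]2Br
F7 | step 2 | (1R,3S,4S)-3-bromo-4-chloro-4-methylcyclohexane-1-carboxylic acid | OC(=O)[C@@H]1CC[C@](C)(Cl)[C@@H](Br)C1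
F8 | step 7 | (2R,4R,6S,9S,10S)-4,10-dibromo-9-chloro-5,5,9-trimethyl-1-methylidenespiro[5.5]undecan-2-yl 4-nitrobenzoate | C=C1[C@H](OC(=O)c3ccc(cc3)[N+](=O)[O-])C[C@@H](Br)C(C)(C)[C@]12CC[C@](C)(Cl)[C@@H](Br)C2
F9 | step 6 | (1RS,4R,6R,9S,10S)-4,10-dibromo-9-chloro-5,5,9-trimethyl-1-[(trimethylsilyl)methyl]spiro[5.5]undecan-1-ol (C1 epimers) | C[Si](C)(C)CC1(O)CC[C@@H](Br)C(C)(C)[C@]12CC[C@](C)(Cl)[C@@H](Br)C2
A1 | alternative 1 | methyl (2R)-2-[(tert-butyldimethylsilyl)oxy]-5,5-dimethyl-1-methylidene-9-oxospiro[5.5]undeca-7,10-diene-4-carboxylate | C=C1[C@H](O[Si](C)(C)C(C)(C)C)CC(C(=O)OC)C(C)(C)C12C=CC(=O)C=C2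
A2 | alternative 1 | methyl (4R)-5-bromo-4-[(tert-butyldimethylsilyl)oxy]-2-[2-(4-hydroxyphenyl)propan-2-yl]hex-5-enoate | C=C(Br)[C@H](O[Si](C)(C)C(C)(C)C)CC(C(=O)OC)C(C)(C)c1ccc(O)cc1
A3 | alternative 2 | (4R,6S)-4-bromo-5,5-dimethyl-1-methylidenespiro[5.5]undec-10-en-9-one | C=C1CC[C@@H](Br)C(C)(C)[C@]12CCC(=O)C=C2
A4 | alternative 2 | (3R)-3-bromo-2,2-dimethyl-6-methylidenecyclohexane-1-carbaldehyde | C=C1CC[C@@H](Br)C(C)(C)C1C=O
A5 | alternative 2 | but-3-en-2-one | CC(=O)C=C
A6 | alternative 3 | (4R)-4-bromo-5,5-dimethyl-1-methylidenespiro[5.5]undecan-9-one ethylene ketal | C=C1CC[C@@H](Br)C(C)(C)C12CCC3(CC2)OCCO3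
A7 | alternative 3 | 8-[(5R)-5-bromo-6-chloro-6-methylheptan-2-ylidene]-1,4-dioxaspiro[4.5]decane | CC(CC[C@@H](Br)C(C)(C)Cl)=C1CCC2(CC1)OCCO2
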